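**Retrosynthetic overview**

1. Target ⇒ open-chain (2E,4Z,6S,7E,9E,11E,13E)-hexaenoic acid (labels C1 = CO2H carbon to C14 = CHPh, kept for all compounds) by one intramolecular Diels–Alder reaction. Bonds C3–C7 and C2–C10 form together, so the cyclohexene and the cyclopentene (its C4=C5 alkene already sits in the tether) are closed in the same step.
2. Hexaenoic acid ⇒ (Z)-vinyl iodide C4–C14 + (E)-3-iodo-2-methylacrylic acid C1–C3 (C3–C4 bond, borylation/Suzuki coupling).
3. (Z)-Vinyl iodide ⇒ α-methyl tetraenal C5–C14 (C4=C5, Stork–Zhao olefination).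
4. Tetraenal ⇒ Roche ester (C5–C7, carrying C6, the only stereocentre set before the cycloaddition) by three E-selective olefinations (C7=C8, C9=C10, C11=C12) and direct oxidation of the C5 silyl ether.

Assumptions: the target is taken exactly as drawn in the SMILES, i.e. the (1R,3aR,4R,5S,7aS) trans-fused enantiomer; the two formyl ylides 3 and 6 are bought as catalogue reagents.

**Route**

Step 1
Reactants: 1 methyl (2R)-3-hydroxy-2-methylpropanoate (Roche ester)
Product: 2 methyl (2R)-2-methyl-3-[(triethylsilyl)oxy]propanoate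
Conditions: Et3SiCl, imidazole, CH2Cl2, 0 °C to rt
Reagents that add atoms: chlorotriethylsilane, CC[Si](Cl)(CC)CC
Why: Silylation of the primary alcohol (silyl ether protection) leaves C6 untouched, and a primary triethylsilyl ether is chosen because it can later be oxidised directly to the aldehyde.

Step 2
Reactants: 2 methyl (2R)-2-methyl-3-[(triethylsilyl)oxy]propanoate; 3 2-(triphenylphosphoranylidene)propanal
Product: 5 (2E,4S)-2,4-dimethyl-5-[(triethylsilyl)oxy]pent-2-enal, via aldehyde 4 (not isolated)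
Conditions: iBu2AlH (1.05 equiv), PhMe, −78 °C; MeOH, then potassium sodium tartrate (aq); dried PhMe layer, 3 (1.3 equiv), 80 °C
Reagents that add atoms: none
Why: Partial ester reduction stops at the aluminium hemiacetal at −78 °C, and the freed aldehyde undergoes a Wittig reaction with the stabilised formyl ylide, which gives the E enal (CHO trans to C6); C6 comes unchanged from 1 and no base is present to epimerise 4.

Step 3
Reactants: 5 (2E,4S)-2,4-dimethyl-5-[(triethylsilyl)oxy]pent-2-enal; 6 2-(triphenylphosphoranylidene)butanal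
Product: 7 (2E,4E,6S)-2-ethyl-4,6-dimethyl-7-[(triethylsilyl)oxy]hepta-2,4-dienal
Conditions: 6 (2 equiv), PhMe, 110 °C, 36 h
Reagents that add atoms: none
Why: Wittig reaction of the stabilised α-formyl ylide with an enal gives the E trisubstituted C9=C10 alkene (C11 trans to C8); the medium is neutral, so the γ-hydrogen at C6 is not removed.

Step 4
Reactants: 7 (2E,4E,6S)-2-ethyl-4,6-dimethyl-7-[(triethylsilyl)oxy]hepta-2,4-dienal; 8 diethyl [(2E)-3-phenylprop-2-en-1-yl]phosphonate (diethyl cinnamylphosphonate)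
Product: 9 triethyl{[(2S,3E,5E,7E,9E)-6-ethyl-2,4-dimethyl-10-phenyldeca-3,5,7,9-tetraen-1-yl]oxy}silane
Conditions: 8, LiN(SiMe3)2, THF, −78 °C; then 7, −78 to 0 °C
Reagents that add atoms: none
Why: Horner–Wadsworth–Emmons olefination with an allylic phosphonate anion gives the E C11=C12 alkene; 1,2-addition at −78 °C is much faster than vinylogous deprotonation at C6.

Step 5
Reactants: 9 triethyl{[(2S,3E,5E,7E,9E)-6-ethyl-2,4-dimethyl-10-phenyldeca-3,5,7,9-tetraen-1-yl]oxy}silane
Product: 10 (2S,3E,5E,7E,9E)-6-ethyl-2,4-dimethyl-10-phenyldeca-3,5,7,9-tetraenal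
Conditions: (COCl)2, DMSO, CH2Cl2, −78 to −30 °C; iPr2NEt, −78 °C; NaH2PO4/Na2HPO4 buffer (pH 7), 0 °C; used crude at once
Reagents that add atoms: none
Why: Swern oxidation applied directly to a primary triethylsilyl ether: chlorodimethylsulfonium chloride cleaves the O–Si bond and the alkoxysulfonium salt collapses to the aldehyde on adding base, so no separate deprotection is needed; the hindered amine and cold quench preserve the α-stereocentre C6 of this β,γ-unsaturated aldehyde.

Step 6
Reactants: 10 (2S,3E,5E,7E,9E)-6-ethyl-2,4-dimethyl-10-phenyldeca-3,5,7,9-tetraenal; 11 propyltriphenylphosphonium bromide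
Product: 15 [(1E,3E,5E,7E,9S,10Z)-5-ethyl-11-iodo-7,9-dimethyltrideca-1,3,5,7,10-pentaen-1-yl]benzene, via propylidene ylide 12 (not isolated), via iodophosphonium salt 13 (not isolated), via iodo-ylide 14 (not isolated)
Conditions: 11 (2.2 equiv), nBuLi, THF, 0 °C; I2, −78 °C; NaN(SiMe3)2, −20 °C; then 10, −78 °C, 1 h
Reagents that add atoms: iodine, II
Why: Stork–Zhao olefination (Wittig reaction of an α-iodoalkylidene ylide): the kinetically formed cis-oxaphosphetane places iodine cis to C6, giving the Z trisubstituted iodide with ethyl trans to C6; the ylide adds at −78 °C faster than it enolises 10, so C6 is kept.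

Step 7
Reactants: 16 diethyl 2-methylpropanedioate (diethyl methylmalonate); 17 triiodomethane (iodoform)
Product: 18 diethyl 2-(diiodomethyl)-2-methylpropanedioate
Conditions: NaH, Et2O, reflux
Reagents that add atoms: none
Why: Alkylation of the malonate enolate with iodoform gives the quaternary diiodomethyl malonate; no stereocentre is formed.

Step 8
Reactants: 18 diethyl 2-(diiodomethyl)-2-methylpropanedioate
Product: 19 (2E)-3-iodo-2-methylprop-2-enoic acid
Conditions: KOH, EtOH–H2O, reflux; then HCl (aq)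
Reagents that add atoms: potassium hydroxide, [K+].[OH-]
Why: Saponification followed by decarboxylative anti-elimination of iodide gives the E β-iodoacrylic acid (iodine trans to CO2H), the thermodynamically favoured isomer.

Step 9
Reactants: 15 [(1E,3E,5E,7E,9S,10Z)-5-ethyl-11-iodo-7,9-dimethyltrideca-1,3,5,7,10-pentaen-1-yl]benzene; 19 (2E)-3-iodo-2-methylprop-2-enoic acid; 20 bis(pinacolato)diboron
Product: 22 (2E,4Z,6S,7E,9E,11E,13E)-4,10-diethyl-2,6,8-trimethyl-14-phenyltetradeca-2,4,7,9,11,13-hexaenoic acid, via alkenylboronate 21 (not isolated)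
Conditions: 20, PdCl2(dppf) (5 mol %), KOPh, PhMe, 50 °C; then 19, K3PO4 (aq), THF, 45 °C; NaH2PO4 (aq) to pH 4 at 0 °C; kept cold and dark
Reagents that add atoms: none
Why: Miyaura borylation followed in the same pot by Suzuki–Miyaura coupling; both proceed with retention at the alkene carbons, so the Z iodide gives the 4Z alkene (C3 cis to C6) and the E iodoacid gives the 2E alkene, and the hexaene is held as its unreactive carboxylate until the cold acidic work-up.

Step 10
Reactants: 22 (2E,4Z,6S,7E,9E,11E,13E)-4,10-diethyl-2,6,8-trimethyl-14-phenyltetradeca-2,4,7,9,11,13-hexaenoic acid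
Product: 23 (1R,3aR,4R,5S,7aS)-3,5-diethyl-1,4,7-trimethyl-5-[(1E,3E)-4-phenylbuta-1,3-dien-1-yl]-3a,4,5,7a-tetrahydro-1H-indene-4-carboxylic acid (target)
Conditions: PhMe (0.005 M), BHT (5 mol %), 85 °C, Ar, dark, 36 h
Reagents that add atoms: none
Why: Proposed new method: a thermal type 1 intramolecular Diels–Alder reaction whose three-atom tether contains the 4Z alkene, so both rings and the stereocentres C2, C3, C7 and C10 form at once under control of C6; the closest known reaction type is the intramolecular Diels–Alder cyclisation of 1,3,8-nonatrienes with saturated tethers that gives spiculane-type hydrindanes; it should work because A(1,3) strain between the C2 methyl, the C4 ethyl and C6 already twists C2=C3 out of conjugation with C4=C5 (so it reacts as an isolated tiglic-acid dienophile), the cis alkene holds C3 next to C7, the carboxyl-endo/tether-exo transition state gives the trans ring fusion (the cis-fused alternative would put both the tether and the C2 methyl endo), the 2E alkene puts the C2 methyl syn to C4, the 7E,9E diene puts the C10 ethyl syn to H7, and the C6–H bond eclipses C7=C8 to avoid the C8 methyl so the dienophile adds anti to the C6 methyl.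

**Compound list**

1 | methyl (2R)-3-hydroxy-2-methylpropanoate | OC[C@@H](C)C(=O)OC | starting material
2 | methyl (2R)-2-methyl-3-[(triethylsilyl)oxy]propanoate | CC[Si](CC)(CC)OC[C@@H](C)C(=O)OC | intermediate
3 | 2-(triphenylphosphoranylidene)propanal | CC(C=O)=P(c1ccccc1)(c1ccccc1)c1ccccc1 | starting material
4 | (2R)-2-methyl-3-[(triethylsilyl)oxy]propanal | CC[Si](CC)(CC)OC[C@@H](C)C=O | intermediate
5 | (2E,4S)-2,4-dimethyl-5-[(triethylsilyl)oxy]pent-2-enal | CC[Si](CC)(CC)OC[C@@H](C)/C=C(C)/C=O | intermediate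
6 | 2-(triphenylphosphoranylidene)butanal | CCC(C=O)=P(c1ccccc1)(c1ccccc1)c1ccccc1 | starting material
7 | (2E,4E,6S)-2-ethyl-4,6-dimethyl-7-[(triethylsilyl)oxy]hepta-2,4-dienal | CC[Si](CC)(CC)OC[C@@H](C)/C=C(C)/C=C(CC)/C=O | intermediate
8 | diethyl [(2E)-3-phenylprop-2-en-1-yl]phosphonate | CCOP(=O)(C/C=C/c1ccccc1)OCC | starting material
9 | triethyl{[(2S,3E,5E,7E,9E)-6-ethyl-2,4-dimethyl-10-phenyldeca-3,5,7,9-tetraen-1-yl]oxy}silane | CC[Si](CC)(CC)OC[C@@H](C)/C=C(C)/C=C(CC)/C=C/C=C/c1ccccc1 | intermediate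
10 | (2S,3E,5E,7E,9E)-6-ethyl-2,4-dimethyl-10-phenyldeca-3,5,7,9-tetraenal | O=C[C@@H](C)/C=C(C)/C=C(CC)/C=C/C=C/c1ccccc1 | intermediate
11 | propyltriphenylphosphonium bromide | CCC[P+](c1ccccc1)(c1ccccc1)c1ccccc1.[Br-] | starting material
12 | triphenyl(propylidene)phosphorane | CCC=P(c1ccccc1)(c1ccccc1)c1ccccc1 | intermediate
13 | (1-iodopropyl)triphenylphosphonium iodide | CCC(I)[P+](c1ccccc1)(c1ccccc1)c1ccccc1.[I-] | intermediate
14 | (1-iodopropylidene)triphenylphosphorane | CCC(I)=P(c1ccccc1)(c1ccccc1)c1ccccc1 | intermediate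
15 | [(1E,3E,5E,7E,9S,10Z)-5-ethyl-11-iodo-7,9-dimethyltrideca-1,3,5,7,10-pentaen-1-yl]benzene | CC/C(I)=C/[C@@H](C)/C=C(C)/C=C(CC)/C=C/C=C/c1ccccc1 | intermediate
16 | diethyl 2-methylpropanedioate | CCOC(=O)C(C)C(=O)OCC | starting material
17 | triiodomethane | IC(I)I | starting material
18 | diethyl 2-(diiodomethyl)-2-methylpropanedioate | CCOC(=O)C(C)(C(I)I)C(=O)OCC | intermediate
19 | (2E)-3-iodo-2-methylprop-2-enoic acid | OC(=O)/C(C)=C/I | intermediate
20 | bis(pinacolato)diboron | CC1(C)OB(OC1(C)C)B1OC(C)(C)C(C)(C)O1 | starting material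
21 | 2-[(3E,5R,6E,8E,10E,12E)-9-ethyl-5,7-dimethyl-13-phenyltrideca-3,6,8,10,12-pentaen-3-yl]-4,4,5,5-tetramethyl-1,3,2-dioxaborolane | CC/C(B1OC(C)(C)C(C)(C)O1)=C/[C@@H](C)/C=C(C)/C=C(CC)/C=C/C=C/c1ccccc1 | intermediate
22 | (2E,4Z,6S,7E,9E,11E,13E)-4,10-diethyl-2,6,8-trimethyl-14-phenyltetradeca-2,4,7,9,11,13-hexaenoic acid | OC(=O)/C(C)=C/C(CC)=C\[C@@H](C)/C=C(C)/C=C(CC)/C=C/C=C/c1ccccc1 | intermediate
23 | (1R,3aR,4R,5S,7aS)-3,5-diethyl-1,4,7-trimethyl-5-[(1E,3E)-4-phenylbuta-1,3-dien-1-yl]-3a,4,5,7a-tetrahydro-1H-indene-4-carboxylic acid | CCC1=C[C@@H](C)[C@@H]2C(C)=C[C@@](/C=C/C=C/c3ccccc3)(CC)[C@](C)(C(=O)O)[C@@H]12 | target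

**Step count and risks**

Total steps: 10. Longest linear sequence: 8 (steps 1, 2, 3, 4, 5, 6, 9, 10).

Step 10 (cycloaddition) is the most likely to fail. The cis alkene in the tether may raise the barrier or favour the cis-fused adduct, and prolonged heating could allow a 1,5-hydrogen shift from C6. The fallback sets out from 22 and comes back at 23. Acid 22 is reduced with LiAlH4 (Et2O, −20 °C) to (2E,4Z,6S,7E,9E,11E,13E)-4,10-diethyl-2,6,8-trimethyl-14-phenyltetradeca-2,4,7,9,11,13-hexaen-1-ol F1. MnO2 (CH2Cl2, rt) then gives the corresponding hexaenal F2, a stronger dienophile. Its cycloaddition is promoted by Me2AlCl (CH2Cl2, −78 °C), where Lewis-acid complexation strengthens the endo preference and the low temperature excludes the hydrogen shift, giving the bicyclic aldehyde F3. Oxidation with NaClO2/NaH2PO4/2-methyl-2-butene (Pinnick oxidation) gives 23.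

Step 6 (Stork–Zhao olefination) is the second risk. Aldehyde 10 is α-chiral and β,γ-unsaturated, so the basic ylide can epimerise or deconjugate it, and yields of this olefination are moderate. The fallback sets out from 10 and comes back at 21. Non-basic dichloro-olefination (CBrCl3, PPh3, MeCN, 0 °C) gives [(1E,3E,5E,7E,9S)-11,11-dichloro-5-ethyl-7,9-dimethylundeca-1,3,5,7,10-pentaen-1-yl]benzene F4. A trans-selective Negishi mono-ethylation (EtZnBr, PdCl2(DPEphos), THF–DMF, rt) replaces the chlorine trans to C6 and gives the (Z)-chloride F5. Miyaura borylation of F5 with 20 (Pd2(dba)3, XPhos, KOAc, dioxane, 80 °C) gives boronate 21, which continues as in step 9.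

Step 9 (borylation/Suzuki coupling) is the third risk. The iodide is hindered, the boronate can protodeboronate, and the polyene acid is sensitive. The fallback sets out from 15 and comes back at 22; it builds C2=C3 by olefination instead of C3–C4 by coupling. Iodine–lithium exchange (tBuLi, Et2O, −78 °C) gives the alkenyllithium F6. Quenching with DMF gives (2Z,4S,5E,7E,9E,11E)-2,8-diethyl-4,6-dimethyl-12-phenyldodeca-2,5,7,9,11-pentaenal F7. A Horner–Wadsworth–Emmons reaction with the dianion of 2-(diethoxyphosphoryl)propanoic acid (2 equiv LiN(SiMe3)2, THF, −78 to 0 °C) then gives the 2E acid 22.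

**Further compounds**

F1 | step 10 | (2E,4Z,6S,7E,9E,11E,13E)-4,10-diethyl-2,6,8-trimethyl-14-phenyltetradeca-2,4,7,9,11,13-hexaen-1-ol | OC/C(C)=C/C(CC)=C\[C@@H](C)/C=C(C)/C=C(CC)/C=C/C=C/c1ccccc1
F2 | step 10 | (2E,4Z,6S,7E,9E,11E,13E)-4,10-diethyl-2,6,8-trimethyl-14-phenyltetradeca-2,4,7,9,11,13-hexaenal | O=C/C(C)=C/C(CC)=C\[C@@H](C)/C=C(C)/C=C(CC)/C=C/C=C/c1ccccc1
F3 | step 10 | (1R,3aR,4R,5S,7aS)-3,5-diethyl-1,4,7-trimethyl-5-[(1E,3E)-4-phenylbuta-1,3-dien-1-yl]-3a,4,5,7a-tetrahydro-1H-indene-4-carbaldehyde | CCC1=C[C@@H](C)[C@@H]2C(C)=C[C@@](/C=C/C=C/c3ccccc3)(CC)[C@](C)(C=O)[C@@H]12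
F4 | step 6 | [(1E,3E,5E,7E,9S)-11,11-dichloro-5-ethyl-7,9-dimethylundeca-1,3,5,7,10-pentaen-1-yl]benzene | ClC(Cl)=C[C@@H](C)/C=C(C)/C=C(CC)/C=C/C=C/c1ccccc1
F5 | step 6 | [(1E,3E,5E,7E,9S,10Z)-11-chloro-5-ethyl-7,9-dimethyltrideca-1,3,5,7,10-pentaen-1-yl]benzene | CC/C(Cl)=C/[C@@H](C)/C=C(C)/C=C(CC)/C=C/C=C/c1ccccc1
F6 | step 9 | [(3E,5R,6E,8E,10E,12E)-9-ethyl-5,7-dimethyl-13-phenyltrideca-3,6,8,10,12-pentaen-3-yl]lithium | CC/C([Li])=C/[C@@H](C)/C=C(C)/C=C(CC)/C=C/C=C/c1ccccc1
F7 | step 9 | (2Z,4S,5E,7E,9E,11E)-2,8-diethyl-4,6-dimethyl-12-phenyldodeca-2,5,7,9,11-pentaenal | CC/C(C=O)=C/[C@@H](C)/C=C(C)/C=C(CC)/C=C/C=C/c1ccccc1
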